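All runs were generated by integration for an exercise; noise was put on by code.

The constants I can read from the earlier runs are two loss constants of starting material and one share of target.

the same everywhere: free catalyst 0.43 mM
- elm: starting material 0.058 M; second substrate 0.087 M; temperature −20 °C; run made earlier
- cedar: starting material 0.13 M; second substrate 0.087 M; temperature −8 °C; run made earlier
- teal: starting material 0.087 M; second substrate 0.0870 M; temperature −15 °C; time 1.0 h
- amber: starting material 0.087 M; second substrate 0.0870 M; temperature 0 °C; time 1.0 h
- green: starting material 0.087 M; second substrate 0.0870 M; at 0 °C until 40 min, from then on at −15 °C; time 1.0 h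

- elm (time / min: target / %, starting material / %): 5.00: 0.4, 99.0; 12.0: 1.2, 97.9; 25.0: 1.5, 96.4; 40.0: 2.2, 93.9
- cedar (time / min: target / %, starting material / %): 5.00: 0.6, 97.2; 12.0: 2.0, 93.2; 25.0: 4.2, 87.0; 40.0: 6.4, 79.9

(readings scatter by 0.3 percentage points)

- the flask that comes out highest in amount of target, in percent of the starting material charged, or "all alike" when all lie within 1.5 percentage points (teal / amber / green / all alike)
- target at the end, in percent of the starting material charged, teal
- target at the end, in percent of the starting material charged, amber
- target at the end, in percent of the starting material charged, green

I treat the loss of starting material as first order. The last readings of the two runs then give 0.00157 /min for elm and 0.00561 /min for cedar, a factor of 3.57. The two charges differ as well as the temperatures, so this order is an assumption.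

What looks nearly constant is the target formed per starting material lost, the selectivity. Elm reads 0.361 and cedar 0.318. That gap is worth 0.26 percentage points of target in elm, about one scatter of 0.3 points. So I freeze the mean as the target share, 0.340.

With the share frozen, target follows the loss, and the decision hangs on the loss. I draw the logarithm of the constant straight against temperature, which gives 0.0131 /min at 0 °C, beyond both runs, and 0.00267 /min at −15 °C. Amber then loses 54.4 %, green 43.8 % and teal 14.8 %. My targets are 18.5 % for amber, 14.9 % for green and 5.03 % for teal. Amber leads green by 3.6 points, more than the margin of 1.5 points. So I charge nothing new, leave the bath at 0 °C for 1.0 h, and skip the cooling at 40 min.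

The forecast names amber as well, with 5 % for teal, 15.5 % for amber and 12.7 % for green, and of the share it says “I take about 0.30 at 0 °C”.

The flasks give 5.80 % in teal, 23.7 % in amber and 18.8 % in green, so amber stands highest.

    catalyst intermediate B → free catalyst + second product (k = 1.20 /min, Ea = 74.0 kJ/mol)
    starting material + free catalyst ⇌ catalyst intermediate A (K = 110 /M, k = 45.0 /M/min, Ea = 47.0 kJ/mol, ΔH = 13.0 kJ/mol)
    starting material → uncatalysed product (k = 0.0110 /min, Ea = 81.0 kJ/mol)
    catalyst intermediate A → free catalyst + target (k = 1.90 /min, Ea = 68.0 kJ/mol)
    second substrate + free catalyst ⇌ catalyst intermediate B (K = 5.10 /M, k = 95.0 /M/min, Ea = 54.0 kJ/mol, ΔH = −5.00 kJ/mol)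
    (constants at 0 °C)

Amber ends with 35 % of its starting material unbound, so it has lost 65.0 % against my 54.4 %, and its share is 0.365 against my 0.340. At the end of green, the path from starting material to uncatalysed product uses starting material at 0.61 times the rate of the path from starting material and free catalyst to catalyst intermediate A, taking the forward step of that path alone. Green charged with 0.0011 M of free catalyst ends with 42.8 % of target and 29 % of starting material left unbound, a share of 0.603 against my 0.340.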